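**Plan**

- Retrosynthesis: the triene is cut at C12–C13 (Suzuki) and at C11/C12 (alkyne carboalumination, one-carbon homologation of a C7 aldehyde). Ring A is then stripped back (C4=CH2 to ketone, C1–Br to ketone, C5–OH to C5–H) to a cis-octalone ketal, which is cut at C5–C6 and C9–C10.
- Enabling feature: in ring B (C5–C10) the C10 methyl is para to C7, and C1 and C4 flank the ring fusion. Ring B therefore maps onto a 2-methylcyclohex-2-enone (C1 carbonyl, C4 ketal) plus a 2-substituted butadiene (C6=C7–C8=C9).
- Forward: ring A is bought as an enone ketal, ring B closes in the Diels–Alder step, ring A is adjusted in the order C5–OH, masked C4 methylene, C1 bromide, and the side chain is joined last.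
- Order in ring A: C1 is parked as a carbinol while C5 is oxidised, because a C1=C2 bromoalkene would make C3 the acidic site of the C4 ketone. C4 is held as a β-hydroxysilane while C1 becomes the bromoalkene and is reduced, because a free C4=CH2 would be reduced too.
- Stereochemistry: C10 from the chiral Lewis acid in the cycloaddition; C5 from peracid attack anti to the C10 methyl; C1 and C7 from axial hydrogen delivery to radicals in the trans-decalin (C7 re-secured by aldehyde equilibration); both side-chain alkenes from syn metalation and stereoretentive coupling.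

Key step: step 5

Remark: locants are skeleton locants (C1 CHBr, C4 C(=CH2), C5 C–OH, C7 side-chain CH, C10 C–CH3, side chain from C11); β is the face of the C10 methyl; the enone ketal starting material 1,4-dioxaspiro[4.5]dec-6-en-8-one is taken as a catalogue compound.

**Route**

Step 1
Reactants: 1 isoprene monoxide (2-methyl-2-vinyloxirane)
Product: 2 2-methylenebut-3-en-1-ol
Conditions: LiN(i-Pr)2, Et2O, 0 °C → rt; H2O
Reagents that add atoms: none
Why: Base-induced epoxide-to-allylic-alcohol isomerisation, in which the amide removes a methyl proton and the oxirane opens to the dienol; no stereocentre is formed.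

Step 2
Reactants: 2 2-methylenebut-3-en-1-ol
Product: 3 tert-butyl[(2-methylenebut-3-en-1-yl)oxy]diphenylsilane
Conditions: TBDPSCl, imidazole, CH2Cl2, 0 °C → rt
Reagents that add atoms: tert-butylchlorodiphenylsilane, CC(C)(C)[Si](Cl)(c1ccccc1)c1ccccc1
Why: Standard silylation of a primary alcohol; the bulky silyl ether is chosen to survive the Lewis acid, hydride, peracid, organolithium and radical steps ahead.

Step 3
Reactants: 4 1,4-dioxaspiro[4.5]dec-6-en-8-one
Product: 5 7-iodo-1,4-dioxaspiro[4.5]dec-6-en-8-one
Conditions: I2, pyridine, CH2Cl2, 0 °C → rt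
Reagents that add atoms: iodine, [I][I]
Why: Johnson α-iodination of an enone (pyridine conjugate addition, iodination of the enolate, elimination), which places iodine only on the α-carbon.

Step 4
Reactants: 5 7-iodo-1,4-dioxaspiro[4.5]dec-6-en-8-one
Product: 6 7-methyl-1,4-dioxaspiro[4.5]dec-6-en-8-one (2-methyl-4,4-ethylenedioxycyclohex-2-enone)
Conditions: ZnMe2, Pd(PPh3)4 (5 mol %), THF, 0 °C → rt
Reagents that add atoms: dimethylzinc, C[Zn]C
Why: Negishi cross-coupling of an α-iodoenone gives the 2-methyl enone with the double-bond position fixed, which dehydrogenation of the methyl ketone would not guarantee.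

Step 5
Reactants: 3 tert-butyl[(2-methylenebut-3-en-1-yl)oxy]diphenylsilane; 6 7-methyl-1,4-dioxaspiro[4.5]dec-6-en-8-one
Product: 7 cis-octalone ketal, (5S,10R)-7-[(tert-butyldiphenylsilyloxy)methyl]-4,4-ethylenedioxy-10-methyl-Δ7-octalin-1-one (5-H and 10-CH3 both β)
Conditions: 3 (3 equiv), AlBr3 complex of (S)-3,3-diphenyl-1-(2-methylphenyl)tetrahydro-1H,3H-pyrrolo[1,2-c][1,3,2]oxazaborole (20 mol %), CH2Cl2, −40 → 0 °C
Reagents that add atoms: none
Why: The AlBr3-activated oxazaborolidine binds the C1 carbonyl of 6 and the enone adds to the diene in a concerted but asynchronous [4+2] cycloaddition in which C5, the electrophilic β-carbon, bonds ahead to C6, the more nucleophilic terminus of the 2-substituted diene, so that CH2OSi ends up on C7, para to C10. The closest known reaction types are the AlCl3- or EtAlCl2-promoted additions of isoprene-type dienes to 2-methylcyclohex-2-enones (carvone included) and the cationic oxazaborolidine-catalysed Diels–Alder reactions of cyclic enones and 4,4-disubstituted cyclohexadienones. Ring B is closed as a cyclohexene by intermolecular suprafacial addition of the four-carbon diene across C5=C10, both σ-bonds (C5–C6 and C9–C10) forming in the same step. C5 and C10 are created together: their cis relationship follows from suprafacial addition to the ring alkene, and the absolute sense from the catalyst, which has to shield the β-face so that the diene adds to the Re face at C2 of 6 and the C10 methyl ends up β. The step needs para regioselectivity, secured by the match of carbonyl polarisation and diene substituent, and enantiofacial selectivity, which rests on the catalyst alone: the (S)-catalyst is assigned by analogy with 2-substituted enals (boron anti to the C=C, aryl group over one face), and this analogy is the least secure element of the route.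

Step 6
Reactants: 7 cis-octalone ketal
Product: 9 1-hydroxy-4-ketone (C1 epimers), via hydroxy ketal 8 (not isolated)
Conditions: NaBH4, MeOH, 0 °C; then 1 M HCl, THF, rt
Reagents that add atoms: water, O
Why: Borohydride reduction of the hindered C1 ketone followed by acid hydrolysis of the dioxolane leaves C4 as the only carbonyl for the enolisation to come; the C1 configuration and any epimerisation at C5 are immaterial because both centres are reset later.

Step 7
Reactants: 9 1-hydroxy-4-ketone (C1 epimers)
Product: 10 bis-silyl compound (C1–OSiMe3 ether and C4=C5 trimethylsilyl enol ether)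
Conditions: Me3SiCl, NaI, Et3N, MeCN, rt → 40 °C
Reagents that add atoms: chlorotrimethylsilane, C[Si](C)(C)Cl
Why: Thermodynamic silyl enol ether formation with Me3SiI made in situ should favour the tetrasubstituted C4=C5 enol ether, since C3 is now an ordinary methylene, and it silylates the C1 hydroxyl in the same operation.

Step 8
Reactants: 10 bis-silyl compound
Product: 13 trans-fused 1,5α-dihydroxy-4-ketone, via silyloxy epoxide 11 (not isolated), via bis-silyl ketol 12 (not isolated)
Conditions: mCPBA (1.0 equiv), NaHCO3, CH2Cl2, −20 °C; then 1 M HCl, THF, 0 °C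
Reagents that add atoms: 3-chloroperbenzoic acid, OOC(=O)c1cccc(Cl)c1
Why: Rubottom oxidation, in which the electron-rich enol ether is epoxidised ahead of the C7=C8 alkene and from the α-face, anti to the axial C10 methyl, so that silyl migration and hydrolysis give the 5α-hydroxy ketone and overwrite the cis fusion with the trans one.

Step 9
Reactants: 13 trans-fused 1,5α-dihydroxy-4-ketone
Product: 14 1,4,5α-triol carrying CH2SiMe3 on C4 (C1 and C4 configurations immaterial)
Conditions: Me3SiCH2Li (5 equiv), CeCl3, THF, −78 → 0 °C; aq. NH4Cl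
Reagents that add atoms: (trimethylsilyl)methyllithium, [Li]C[Si](C)(C)C
Why: First half of a Peterson methylenation in its cerium-mediated form, which adds to hindered, enolisable ketones without enolisation; the β-hydroxysilane holds C4 as neither ketone nor alkene through the hydrazone and radical-reduction steps.

Step 10
Reactants: 14 1,4,5α-triol
Product: 15 4,5α-dihydroxy-4-[(trimethylsilyl)methyl]-1-ketone
Conditions: IBX, DMSO, rt
Reagents that add atoms: none
Why: IBX oxidises the only secondary alcohol and is chosen because it does not cleave the ditertiary 4,5-diol.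

Step 11
Reactants: 15 4,5α-dihydroxy-1-ketone
Product: 16 C1 hydrazone of 15
Conditions: N2H4·H2O, Et3N, EtOH, 80 °C
Reagents that add atoms: hydrazine, NN
Why: Hydrazone formation at the only carbonyl under Barton's weakly basic conditions, which generate no alkoxide and so should not trigger retro-aldol opening of the C5–C10 bond of this β-hydroxy ketone.

Step 12
Reactants: 16 C1 hydrazone
Product: 17 1-bromo-Δ1,Δ7-diene-4,5α-diol (vinyl bromide)
Conditions: NBS (2.2 equiv), pyridine, −10 → 0 °C
Reagents that add atoms: N-bromosuccinimide, O=C1CCC(=O)N1Br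
Why: Barton-type vinyl halide synthesis, in which the hydrazone is oxidised to the diazoalkane, brominated at carbon, and loses N2 and the C2 proton; C2 is the only position from which a proton can be lost, and the hydrazone nitrogen is far more nucleophilic than the trisubstituted alkene.

Step 13
Reactants: 17 vinyl bromide
Product: 18 1β-bromo-7β-[(tert-butyldiphenylsilyloxy)methyl]-10β-methyl-4-[(trimethylsilyl)methyl]-trans-decalin-4,5α-diol
Conditions: Mn(dpm)3 (cat.), PhSiH3, t-BuOOH, i-PrOH, rt
Reagents that add atoms: none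
Why: Manganese-hydride hydrogen-atom-transfer hydrogenation (Mukaiyama-type, Shenvi's conditions), known to reduce haloalkenes with retention of halogen: H adds to C2 and C8, and the C1 (α-bromo) and C7 (tertiary) radicals should take up the second hydrogen axially on the α-face of the rigid trans-decalin, anti to the axial C10 methyl, leaving Br and CH2OSi equatorial (1β, 7β).

Step 14
Reactants: 18 saturated bromo diol
Product: 19 1β-bromo-7β-[(tert-butyldiphenylsilyloxy)methyl]-10β-methyl-4-methylene-trans-decalin-5α-ol
Conditions: BF3·OEt2 (1.2 equiv), CH2Cl2, −78 → −20 °C; aq. NaHCO3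
Reagents that add atoms: none
Why: Acid-promoted (anti) Peterson elimination, in which ionisation at C4 is driven by the β-silicon effect and outruns reaction at the C5 carbinol; acid is chosen over base because a C5 alkoxide is aligned for Grob fragmentation with the equatorial C1 bromide.

Step 15
Reactants: 19 silyl ether
Product: 20 1β-bromo-7β-(hydroxymethyl)-10β-methyl-4-methylene-trans-decalin-5α-ol
Conditions: Bu4NF, AcOH, THF, 0 °C → rt
Reagents that add atoms: none
Why: Fluoride cleavage of the primary silyl ether, buffered with acetic acid so that no free C5 alkoxide is generated.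

Step 16
Reactants: 20 diol
Product: 21 7β-carbaldehyde (1β-bromo-5α-hydroxy-10β-methyl-4-methylene-trans-decalin-7β-carbaldehyde)
Conditions: Dess–Martin periodinane, NaHCO3, CH2Cl2, 0 °C → rt
Reagents that add atoms: none
Why: Dess–Martin oxidation of the primary alcohol; the tertiary allylic alcohol cannot be oxidised and, unlike with a chromium oxidant, is not at risk of oxidative transposition.

Step 17
Reactants: 21 aldehyde
Product: 22 7β-ethynyl compound (1β-bromo-7β-ethynyl-10β-methyl-4-methylene-trans-decalin-5α-ol)
Conditions: K2CO3, MeOH, rt; then dimethyl (1-diazo-2-oxopropyl)phosphonate, 0 °C → rt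
Reagents that add atoms: dimethyl (1-diazo-2-oxopropyl)phosphonate, CC(=O)C(=[N+]=[N-])P(=O)(OC)OC
Why: Carbonate in methanol equilibrates C7 through the enolate towards the equatorial (7β) aldehyde, which avoids the syn-axial clash with the C5 hydroxyl, and the Seyferth–Gilbert homologation with the Ohira–Bestmann reagent then converts that aldehyde into the alkyne and fixes C7; carbonate is too weak a base to build up the C5 alkoxide.

Step 18
Reactants: 22 alkyne
Product: 24 (E)-alkenyl iodide, via alkenylalane 23 (not isolated)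
Conditions: AlMe3 (4 equiv), Cp2ZrCl2 (0.5 equiv), CH2Cl2, 0 °C → rt; then I2, THF, −30 °C; aq. Na2S2O3/NaHCO3
Reagents that add atoms: trimethylaluminium, C[Al](C)C; iodine, [I][I]
Why: Negishi zirconium-catalysed carboalumination adds CH3 and Al syn across the terminal alkyne with Al on the terminal carbon, and iodinolysis with retention gives the E iodide; the 1,1-disubstituted alkene is inert under these conditions and the tertiary alcohol is carried as its aluminium alkoxide.

Step 19
Reactants: 25 2-methylbut-1-en-3-yne
Product: 26 (E)-4,4,5,5-tetramethyl-2-(3-methylbuta-1,3-dien-1-yl)-1,3,2-dioxaborolane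
Conditions: pinacolborane, Cp2Zr(H)Cl (5 mol %), Et3N (10 mol %), CH2Cl2, rt, sealed vessel
Reagents that add atoms: pinacolborane, B1OC(C)(C)C(C)(C)O1
Why: Zirconocene-catalysed syn hydroboration of the terminal alkyne gives the E dienylboronate and leaves the 1,1-disubstituted alkene untouched.

Step 20
Reactants: 24 (E)-alkenyl iodide; 26 (E)-dienylboronate
Product: 27 target, 1β-bromo-10β-methyl-4-methylene-7β-[(2E,4E)-6-methylhepta-2,4,6-trien-2-yl]-trans-decalin-5α-ol
Conditions: Pd(dppf)Cl2 (5 mol %), K3PO4 (aq), THF, rt → 40 °C, degassed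
Reagents that add atoms: none
Why: Suzuki–Miyaura coupling proceeds with retention at both sp2 carbons to give the E,E-triene; the alkenyl iodide reacts far faster than the unactivated secondary bromide and the mild aqueous base should not cause fragmentation.

**Compound list**

1 | isoprene monoxide (2-methyl-2-vinyloxirane, racemic) | CC1(CO1)C=C | starting material
2 | 2-methylenebut-3-en-1-ol | C=CC(=C)CO | intermediate
3 | tert-butyl[(2-methylenebut-3-en-1-yl)oxy]diphenylsilane | C=CC(=C)CO[Si](c1ccccc1)(c1ccccc1)C(C)(C)C | intermediate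
4 | 1,4-dioxaspiro[4.5]dec-6-en-8-one | O=C1C=CC2(CC1)OCCO2 | starting material
5 | 7-iodo-1,4-dioxaspiro[4.5]dec-6-en-8-one | O=C1C(I)=CC2(CC1)OCCO2 | intermediate
6 | 7-methyl-1,4-dioxaspiro[4.5]dec-6-en-8-one | CC1=CC2(CCC1=O)OCCO2 | intermediate
7 | cis-octalone ketal, (5S,10R), 5-H and 10-CH3 β, C7=C8, CH2OTBDPS on C7 | CC(C)(C)[Si](c3ccccc3)(c3ccccc3)OCC1=CC[C@@]2(C)C(=O)CCC3(OCCO3)[C@H]2C1 | intermediate
8 | hydroxy ketal (C1 carbinol of 7, C1 epimers; not isolated) | CC(C)(C)[Si](c3ccccc3)(c3ccccc3)OCC1=CC[C@@]2(C)C(O)CCC3(OCCO3)[C@H]2C1 | intermediate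
9 | 1-hydroxy-4-ketone (C1 epimers; cis fusion drawn, C5 epimerisable) | CC(C)(C)[Si](c3ccccc3)(c3ccccc3)OCC1=CC[C@@]2(C)C(O)CCC(=O)[C@H]2C1 | intermediate
10 | bis-silyl compound: C1–OSiMe3 ether, C4=C5 trimethylsilyl enol ether | CC(C)(C)[Si](c3ccccc3)(c3ccccc3)OCC1=CC[C@@]2(C)C(O[Si](C)(C)C)CCC(O[Si](C)(C)C)=C2C1 | intermediate
11 | 4α,5α-silyloxy epoxide of 10 (not isolated) | CC(C)(C)[Si](c3ccccc3)(c3ccccc3)OCC1=CC[C@@]2(C)C(O[Si](C)(C)C)CC[C@@]4(O[Si](C)(C)C)O[C@@]24C1 | intermediate
12 | trans-fused 1,5α-bis(trimethylsilyloxy)-4-ketone (not isolated) | CC(C)(C)[Si](c3ccccc3)(c3ccccc3)OCC1=CC[C@@]2(C)C(O[Si](C)(C)C)CCC(=O)[C@]2(O[Si](C)(C)C)C1 | intermediate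
13 | trans-fused 1,5α-dihydroxy-4-ketone (C1 epimers) | CC(C)(C)[Si](c3ccccc3)(c3ccccc3)OCC1=CC[C@@]2(C)C(O)CCC(=O)[C@]2(O)C1 | intermediate
14 | 1,4,5α-triol with CH2SiMe3 on C4 (C1, C4 unassigned) | CC(C)(C)[Si](c3ccccc3)(c3ccccc3)OCC1=CC[C@@]2(C)C(O)CCC(O)(C[Si](C)(C)C)[C@]2(O)C1 | intermediate
15 | 4,5α-dihydroxy-4-[(trimethylsilyl)methyl]-1-ketone | CC(C)(C)[Si](c3ccccc3)(c3ccccc3)OCC1=CC[C@@]2(C)C(=O)CCC(O)(C[Si](C)(C)C)[C@]2(O)C1 | intermediate
16 | C1 hydrazone of 15 | CC(C)(C)[Si](c3ccccc3)(c3ccccc3)OCC1=CC[C@@]2(C)C(=NN)CCC(O)(C[Si](C)(C)C)[C@]2(O)C1 | intermediate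
17 | 1-bromo-Δ1,Δ7-diene-4,5α-diol | CC(C)(C)[Si](c3ccccc3)(c3ccccc3)OCC1=CC[C@@]2(C)C(Br)=CCC(O)(C[Si](C)(C)C)[C@]2(O)C1 | intermediate
18 | 1β-bromo-7β-(TBDPS-oxymethyl)-4-[(trimethylsilyl)methyl]-trans-decalin-4,5α-diol | CC(C)(C)[Si](c3ccccc3)(c3ccccc3)OC[C@@H]1CC[C@@]2(C)[C@H](Br)CCC(O)(C[Si](C)(C)C)[C@]2(O)C1 | intermediate
19 | 1β-bromo-7β-(TBDPS-oxymethyl)-10β-methyl-4-methylene-trans-decalin-5α-ol | CC(C)(C)[Si](c3ccccc3)(c3ccccc3)OC[C@@H]1CC[C@@]2(C)[C@H](Br)CCC(=C)[C@]2(O)C1 | intermediate
20 | 1β-bromo-7β-(hydroxymethyl)-10β-methyl-4-methylene-trans-decalin-5α-ol | OC[C@@H]1CC[C@@]2(C)[C@H](Br)CCC(=C)[C@]2(O)C1 | intermediate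
21 | 1β-bromo-5α-hydroxy-10β-methyl-4-methylene-trans-decalin-7β-carbaldehyde | O=C[C@@H]1CC[C@@]2(C)[C@H](Br)CCC(=C)[C@]2(O)C1 | intermediate
22 | 1β-bromo-7β-ethynyl-10β-methyl-4-methylene-trans-decalin-5α-ol | C#C[C@@H]1CC[C@@]2(C)[C@H](Br)CCC(=C)[C@]2(O)C1 | intermediate
23 | (E)-alkenyl(dimethyl)alane, C5–O as O–AlMe2 (not isolated) | C[Al](C)/C=C(\C)[C@@H]1CC[C@@]2(C)[C@H](Br)CCC(=C)[C@]2(O[Al](C)C)C1 | intermediate
24 | 1β-bromo-7β-[(E)-1-iodoprop-1-en-2-yl]-10β-methyl-4-methylene-trans-decalin-5α-ol | I/C=C(\C)[C@@H]1CC[C@@]2(C)[C@H](Br)CCC(=C)[C@]2(O)C1 | intermediate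
25 | 2-methylbut-1-en-3-yne | C=C(C)C#C | starting material
26 | (E)-4,4,5,5-tetramethyl-2-(3-methylbuta-1,3-dien-1-yl)-1,3,2-dioxaborolane | C=C(C)/C=C/B1OC(C)(C)C(C)(C)O1 | intermediate
27 | target: 1β-bromo-10β-methyl-4-methylene-7β-[(2E,4E)-6-methylhepta-2,4,6-trien-2-yl]-trans-decalin-5α-ol | C=C(C)/C=C/C=C(\C)[C@@H]1CC[C@@]2(C)[C@H](Br)CCC(=C)[C@]2(O)C1 | target

**Count and risks**

Total: 20 steps. Longest linear sequence: 17 steps (4 → 5 → 6 → 7 → 9 → 10 → 13 → 14 → 15 → 16 → 17 → 18 → 19 → 20 → 21 → 22 → 24 → 27).

The three steps most likely to fail: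

First, step 5. The cycloaddition may stall on the trisubstituted enone with its fully substituted γ-carbon, or proceed with poor or inverted enantiofacial discrimination, because an α-methyl enone cannot use the α-C–H binding mode on which this catalyst class normally relies. The fallback sets out from 3 and 6: EtAlCl2 (toluene, 0 °C → rt) gives the racemic cis-octalone ketal F1, whose antipodes are separated by preparative supercritical-fluid chromatography on a polysaccharide chiral stationary phase. The (5S,10R) antipode is 7, where the route is rejoined.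

Second, step 7. Enolisation of the C4 ketone may leak towards C3, so that step 8 oxidises C3 as well as C5. The fallback sets out from 9 and removes the choice. LiN(i-Pr)2 (2.2 equiv) and Me3SiCl at −78 °C give the kinetic C3=C4 bis-silyl enol ether F2. Pd(OAc)2 in MeCN (Saegusa–Ito oxidation) with acidic work-up gives the C2=C3 enone F3, whose only enolisable position is C5. LiN(i-Pr)2 followed by 2-(phenylsulfonyl)-3-phenyloxaziridine hydroxylates C5 from the α-face to give the 5α-hydroxy enone F4. [(Ph3P)CuH]6 then reduces the enone C=C and the route is rejoined at 13.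

Third, step 13. Hydrogen-atom transfer to the trisubstituted bromoalkene may be slow, may cost the bromine, or may deliver hydrogen to C1 from the β-face. The fallback sets out from 17: hydroxyl-directed hydrogenation with [Ir(cod)(PCy3)(py)]PF6 under H2 in CH2Cl2, in which the C5 hydroxyl steers both additions to the α-face, gives 18 directly. It makes no compound outside the list (F0).

Further compounds
F1 | step 5 | racemic cis-octalone ketal (7 and its mirror image) | CC(C)(C)[Si](c3ccccc3)(c3ccccc3)OCC1=CC[C@@]2(C)C(=O)CCC3(OCCO3)[C@H]2C1.CC(C)(C)[Si](c3ccccc3)(c3ccccc3)OCC1=CC[C@]2(C)C(=O)CCC3(OCCO3)[C@@H]2C1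
F2 | step 7 | kinetic bis-silyl compound: C1–OSiMe3 ether, C3=C4 trimethylsilyl enol ether | CC(C)(C)[Si](c3ccccc3)(c3ccccc3)OCC1=CC[C@@]2(C)C(O[Si](C)(C)C)CC=C(O[Si](C)(C)C)[C@H]2C1
F3 | step 7 | 1-hydroxy-Δ2-en-4-one (C2=C3 enone) | CC(C)(C)[Si](c3ccccc3)(c3ccccc3)OCC1=CC[C@@]2(C)C(O)C=CC(=O)[C@H]2C1
F4 | step 7 | 1,5α-dihydroxy-Δ2-en-4-one | CC(C)(C)[Si](c3ccccc3)(c3ccccc3)OCC1=CC[C@@]2(C)C(O)C=CC(=O)[C@]2(O)C1
F0 | step 13 | none | none
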